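Rings are lettered A to H from the 2,4,6-trihydroxyphenyl end. Ring B bears oxygen at C1 (ether to ring A), C3, C4 and C5 (ether to ring C); a formyl group put temporarily on C4 in place of its hydroxyl makes C1 para and C3/C5 ortho to an acceptor. Everything rests on cutting the three C–O bonds at C1, C5 and C3 of ring B: in one flask 2,4,6-trifluorobenzaldehyde takes up ring A phenoxide, the permethylated hexamer phenol of rings C to H and methoxide in turn. The hexamer is grown ring by ring through formyl-activated aryl ether couplings, each followed by Dakin unmasking; a last Dakin oxidation and global demethylation complete the target.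

Key step: step 11

Remark on numbering: in rings B to H, C1 is the carbon bonded to the ether oxygen on the ring A side. Rings C, E and G carry oxygen on C1, C3, C4, C5 and C6 (C6 is the ether towards ring H). Rings D and F carry oxygen on C1, C3, C5 and C4 (C4 is the ether towards ring H). Ring H carries oxygen on C1, C3, C4 and C5. Ring A is numbered from its single ether carbon.

Remark on chemistry: the target has no stereocentre. Compounds 1, 2, 6, 19 and 20 are taken as purchasable. All phenols and the final polyphenol are handled under argon.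

Step 1
Reactants: 1 3,4,5-trimethoxyphenol (ring H); 2 2-bromo-3,4,5-trimethoxybenzaldehyde (ring G)
Product: 3 3,4,5-trimethoxy-2-(3,4,5-trimethoxyphenoxy)benzaldehyde (rings G–H aldehyde)
Conditions: CuI (10 mol%), picolinic acid (20 mol%), K3PO4, DMSO, 90 °C, Ar
Reagents that add atoms: none
Why: Ullmann-type copper-catalysed C–O coupling in which the ortho-formyl group of 2 assists insertion into the C–Br bond and phenol 1 has no ortho substituent, a pairing well established for 2-bromo-3,4,5-trimethoxybenzoyl electrophiles.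

Step 2
Reactants: 3 rings G–H aldehyde
Product: 5 3,4,5-trimethoxy-2-(3,4,5-trimethoxyphenoxy)phenol (rings G–H phenol), via dimer aryl formate 4 (not isolated)
Conditions: mCPBA, CH2Cl2, 0 °C to rt; then K2CO3, MeOH, rt
Reagents that add atoms: mCPBA, OOC(=O)c1cccc(Cl)c1
Why: Dakin-type oxidation run as a Baeyer–Villiger reaction, in which the electron-rich aryl group with ortho and para oxygen donors migrates in preference to hydrogen to give the aryl formate, followed by mild methanolysis that frees the hydroxyl on C1 of ring G without touching the diaryl ether.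

Step 3
Reactants: 5 rings G–H phenol; 6 4-bromo-3,5-dimethoxybenzaldehyde (ring F)
Product: 7 3,5-dimethoxy-4-[3,4,5-trimethoxy-2-(3,4,5-trimethoxyphenoxy)phenoxy]benzaldehyde (rings F–H aldehyde)
Conditions: CuI (20 mol%), picolinic acid (40 mol%), K3PO4, DMSO, 110 °C, Ar
Reagents that add atoms: none
Why: Ullmann-type C–O coupling under picolinic acid conditions suited to ortho-substituted partners, helped by the para-formyl group of 6, which makes the C–Br bond between the two methoxy groups more reactive and at the same time serves as the latent C1 oxygen of ring F.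

Step 4
Reactants: 7 rings F–H aldehyde
Product: 9 3,5-dimethoxy-4-[3,4,5-trimethoxy-2-(3,4,5-trimethoxyphenoxy)phenoxy]phenol (rings F–H phenol), via trimer aryl formate 8 (not isolated)
Conditions: mCPBA, CH2Cl2, 0 °C to rt; then K2CO3, MeOH, rt
Reagents that add atoms: mCPBA, OOC(=O)c1cccc(Cl)c1
Why: Baeyer–Villiger/Dakin sequence on a 3,5-dimethoxy-4-aryloxybenzaldehyde, the substitution pattern of the standard conversion of 3,4,5-trimethoxybenzaldehyde into 3,4,5-trimethoxyphenol, so aryl migration and formate cleavage should proceed as in step 2.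

Step 5
Reactants: 9 rings F–H phenol; 2 2-bromo-3,4,5-trimethoxybenzaldehyde (ring E)
Product: 10 2-{3,5-dimethoxy-4-[3,4,5-trimethoxy-2-(3,4,5-trimethoxyphenoxy)phenoxy]phenoxy}-3,4,5-trimethoxybenzaldehyde (rings E–H aldehyde)
Conditions: CuI (10 mol%), picolinic acid (20 mol%), K3PO4, DMSO, 90 °C, Ar
Reagents that add atoms: none
Why: Ullmann-type C–O coupling of the same kind as step 1, with a phenol whose two ortho positions carry hydrogen and an aryl bromide activated by its ortho-formyl group.

Step 6
Reactants: 10 rings E–H aldehyde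
Product: 12 permethylated rings E–H tetramer phenol (hydroxyl on C1 of ring E), via tetramer aryl formate 11 (not isolated)
Conditions: mCPBA, CH2Cl2, 0 °C to rt; then K2CO3, MeOH, rt
Reagents that add atoms: mCPBA, OOC(=O)c1cccc(Cl)c1
Why: Baeyer–Villiger/Dakin sequence on the same 2-aryloxy-3,4,5-trimethoxybenzaldehyde unit as in step 2, so the aryl group should migrate and the formate should be cleaved by methanolysis.

Step 7
Reactants: 12 rings E–H tetramer phenol; 6 4-bromo-3,5-dimethoxybenzaldehyde (ring D)
Product: 13 permethylated rings D–H pentamer aldehyde (formyl on C1 of ring D)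
Conditions: CuI (20 mol%), picolinic acid (40 mol%), K3PO4, DMSO, 110 °C, Ar
Reagents that add atoms: none
Why: Ullmann-type C–O coupling identical in its reacting atoms to step 3, since the phenol again carries one ortho aryloxy group and the bromide is activated by its para-formyl group.

Step 8
Reactants: 13 rings D–H pentamer aldehyde
Product: 15 permethylated rings D–H pentamer phenol (hydroxyl on C1 of ring D), via pentamer aryl formate 14 (not isolated)
Conditions: mCPBA, CH2Cl2, 0 °C to rt; then K2CO3, MeOH, rt
Reagents that add atoms: mCPBA, OOC(=O)c1cccc(Cl)c1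
Why: Baeyer–Villiger/Dakin sequence on the same 3,5-dimethoxy-4-aryloxybenzaldehyde unit as in step 4.

Step 9
Reactants: 15 rings D–H pentamer phenol; 2 2-bromo-3,4,5-trimethoxybenzaldehyde (ring C)
Product: 16 permethylated rings C–H hexamer aldehyde (formyl on C1 of ring C)
Conditions: CuI (10 mol%), picolinic acid (20 mol%), K3PO4, DMSO, 90 °C, Ar
Reagents that add atoms: none
Why: Ullmann-type C–O coupling of the same kind as steps 1 and 5, using a phenol without ortho substituents and the ortho-formyl-activated bromide.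

Step 10
Reactants: 16 rings C–H hexamer aldehyde
Product: 18 permethylated rings C–H hexamer phenol (hydroxyl on C1 of ring C), via hexamer aryl formate 17 (not isolated)
Conditions: mCPBA, CH2Cl2, 0 °C to rt; then K2CO3, MeOH, rt
Reagents that add atoms: mCPBA, OOC(=O)c1cccc(Cl)c1
Why: Baeyer–Villiger/Dakin sequence as in steps 2 and 6, which should deliver the free hydroxyl on C1 of ring C needed as the nucleophile of the key step.

Step 11
Reactants: 19 2,4,6-trifluorobenzaldehyde (ring B core); 20 2,4,6-trimethoxyphenol (ring A); 18 permethylated rings C–H hexamer phenol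
Product: 23 permethylated octamer aldehyde (formyl on C4 of ring B), via difluoro diaryl ether aldehyde 21 (not isolated), via monofluoro octamer aldehyde 22 (not isolated)
Conditions: 20 (1.0 equiv), K2CO3, DMSO, rt; then 18 (1.0 equiv), K2CO3, 55 °C; then NaOMe, 75 °C
Reagents that add atoms: sodium methoxide, [Na+].[O-]C
Why: Each substitution is an addition–elimination SNAr in which the phenoxide or methoxide adds to a C–F carbon and the Meisenheimer anion is delocalised into the formyl group (para for C1, ortho for C5 and C3 of ring B) before fluoride leaves. The closest known reaction type is the stepwise SNAr of polyfluorobenzaldehydes with phenoxides and alkoxides. No ring is closed and no stereocentre is formed. The first stage needs para selectivity, which should come from phenoxide 20: with two ortho methoxy groups and as a dissociated potassium salt in DMSO it should prefer the fluorine flanked by two hydrogens over those beside the formyl group, after which the two remaining fluorines of 21 are equivalent. Single substitution at each stage should follow from the deactivation that every new aryloxy donor imposes, so one equivalent of 18 should react at 55 °C and methoxide only at 75 °C, where C–F displacement should outrun exchange of the aryloxy groups.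

Step 12
Reactants: 23 permethylated octamer aldehyde
Product: 25 permethylated octamer phenol (free hydroxyl on C4 of ring B and twenty methoxy groups), via octamer aryl formate 24 (not isolated)
Conditions: mCPBA, CH2Cl2, 0 °C to rt; then K2CO3, MeOH, rt
Reagents that add atoms: mCPBA, OOC(=O)c1cccc(Cl)c1
Why: Baeyer–Villiger oxidation of a 2,6-dioxygenated 4-aryloxybenzaldehyde, a class in which aryl migration is strongly favoured, followed by methanolysis of the formate; with a small excess of peracid at low temperature the aldehyde should react faster than any methoxylated ring.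

Step 13
Reactants: 25 permethylated octamer phenol
Product: 26 target octamer CNP0175816.0 (twenty-one free hydroxyls)
Conditions: BBr3 (excess), CH2Cl2, −78 °C to rt; then H2O; reversed-phase chromatography under Ar
Reagents that add atoms: none
Why: Lewis acid mediated cleavage of aryl methyl ethers by BBr3 (boron coordinates the oxygen, bromide attacks the methyl group), a reaction that leaves diaryl ether C–O bonds intact, so all twenty methoxy groups should become hydroxyls once the borate esters are hydrolysed.

Compound list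
1 | 3,4,5-trimethoxyphenol | COc1cc(O)cc(OC)c1OC | starting material
2 | 2-bromo-3,4,5-trimethoxybenzaldehyde | COc1cc(C=O)c(Br)c(OC)c1OC | starting material
3 | 3,4,5-trimethoxy-2-(3,4,5-trimethoxyphenoxy)benzaldehyde (rings G–H aldehyde) | O=Cc1cc(OC)c(OC)c(OC)c1Oc1cc(OC)c(OC)c(OC)c1 | intermediate
4 | 3,4,5-trimethoxy-2-(3,4,5-trimethoxyphenoxy)phenyl formate (formed in the flask, not isolated) | O=COc1cc(OC)c(OC)c(OC)c1Oc1cc(OC)c(OC)c(OC)c1 | intermediate
5 | 3,4,5-trimethoxy-2-(3,4,5-trimethoxyphenoxy)phenol (rings G–H phenol) | Oc1cc(OC)c(OC)c(OC)c1Oc1cc(OC)c(OC)c(OC)c1 | intermediate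
6 | 4-bromo-3,5-dimethoxybenzaldehyde | O=Cc1cc(OC)c(Br)c(OC)c1 | starting material
7 | 3,5-dimethoxy-4-[3,4,5-trimethoxy-2-(3,4,5-trimethoxyphenoxy)phenoxy]benzaldehyde (rings F–H aldehyde) | O=Cc1cc(OC)c(Oc2cc(OC)c(OC)c(OC)c2Oc2cc(OC)c(OC)c(OC)c2)c(OC)c1 | intermediate
8 | formate ester of phenol 9 (formed in the flask, not isolated) | O=COc1cc(OC)c(Oc2cc(OC)c(OC)c(OC)c2Oc2cc(OC)c(OC)c(OC)c2)c(OC)c1 | intermediate
9 | 3,5-dimethoxy-4-[3,4,5-trimethoxy-2-(3,4,5-trimethoxyphenoxy)phenoxy]phenol (rings F–H phenol) | Oc1cc(OC)c(Oc2cc(OC)c(OC)c(OC)c2Oc2cc(OC)c(OC)c(OC)c2)c(OC)c1 | intermediate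
10 | 2-{3,5-dimethoxy-4-[3,4,5-trimethoxy-2-(3,4,5-trimethoxyphenoxy)phenoxy]phenoxy}-3,4,5-trimethoxybenzaldehyde (rings E–H aldehyde) | O=Cc1cc(OC)c(OC)c(OC)c1Oc1cc(OC)c(Oc2cc(OC)c(OC)c(OC)c2Oc2cc(OC)c(OC)c(OC)c2)c(OC)c1 | intermediate
11 | formate ester of phenol 12 (formed in the flask, not isolated) | O=COc1cc(OC)c(OC)c(OC)c1Oc1cc(OC)c(Oc2cc(OC)c(OC)c(OC)c2Oc2cc(OC)c(OC)c(OC)c2)c(OC)c1 | intermediate
12 | permethylated rings E–H tetramer phenol, hydroxyl on C1 of ring E | Oc1cc(OC)c(OC)c(OC)c1Oc1cc(OC)c(Oc2cc(OC)c(OC)c(OC)c2Oc2cc(OC)c(OC)c(OC)c2)c(OC)c1 | intermediate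
13 | permethylated rings D–H pentamer aldehyde, formyl on C1 of ring D | O=Cc1cc(OC)c(Oc2cc(OC)c(OC)c(OC)c2Oc2cc(OC)c(Oc3cc(OC)c(OC)c(OC)c3Oc3cc(OC)c(OC)c(OC)c3)c(OC)c2)c(OC)c1 | intermediate
14 | formate ester of phenol 15 (formed in the flask, not isolated) | O=COc1cc(OC)c(Oc2cc(OC)c(OC)c(OC)c2Oc2cc(OC)c(Oc3cc(OC)c(OC)c(OC)c3Oc3cc(OC)c(OC)c(OC)c3)c(OC)c2)c(OC)c1 | intermediate
15 | permethylated rings D–H pentamer phenol, hydroxyl on C1 of ring D | Oc1cc(OC)c(Oc2cc(OC)c(OC)c(OC)c2Oc2cc(OC)c(Oc3cc(OC)c(OC)c(OC)c3Oc3cc(OC)c(OC)c(OC)c3)c(OC)c2)c(OC)c1 | intermediate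
16 | permethylated rings C–H hexamer aldehyde, formyl on C1 of ring C | O=Cc1cc(OC)c(OC)c(OC)c1Oc1cc(OC)c(Oc2cc(OC)c(OC)c(OC)c2Oc2cc(OC)c(Oc3cc(OC)c(OC)c(OC)c3Oc3cc(OC)c(OC)c(OC)c3)c(OC)c2)c(OC)c1 | intermediate
17 | formate ester of phenol 18 (formed in the flask, not isolated) | O=COc1cc(OC)c(OC)c(OC)c1Oc1cc(OC)c(Oc2cc(OC)c(OC)c(OC)c2Oc2cc(OC)c(Oc3cc(OC)c(OC)c(OC)c3Oc3cc(OC)c(OC)c(OC)c3)c(OC)c2)c(OC)c1 | intermediate
18 | permethylated rings C–H hexamer phenol, hydroxyl on C1 of ring C | Oc1cc(OC)c(OC)c(OC)c1Oc1cc(OC)c(Oc2cc(OC)c(OC)c(OC)c2Oc2cc(OC)c(Oc3cc(OC)c(OC)c(OC)c3Oc3cc(OC)c(OC)c(OC)c3)c(OC)c2)c(OC)c1 | intermediate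
19 | 2,4,6-trifluorobenzaldehyde | O=Cc1c(F)cc(F)cc1F | starting material
20 | 2,4,6-trimethoxyphenol | COc1cc(OC)c(O)c(OC)c1 | starting material
21 | 2,6-difluoro-4-(2,4,6-trimethoxyphenoxy)benzaldehyde (formed in the flask, not isolated) | COc1cc(OC)c(Oc2cc(F)c(C=O)c(F)c2)c(OC)c1 | intermediate
22 | permethylated octamer aldehyde with fluorine still on C3 of ring B (formed in the flask, not isolated) | COc1cc(OC)c(Oc2cc(F)c(C=O)c(Oc3cc(OC)c(OC)c(OC)c3Oc3cc(OC)c(Oc4cc(OC)c(OC)c(OC)c4Oc4cc(OC)c(Oc5cc(OC)c(OC)c(OC)c5Oc5cc(OC)c(OC)c(OC)c5)c(OC)c4)c(OC)c3)c2)c(OC)c1 | intermediate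
23 | permethylated octamer aldehyde, formyl on C4 of ring B | COc1cc(OC)c(Oc2cc(OC)c(C=O)c(Oc3cc(OC)c(OC)c(OC)c3Oc3cc(OC)c(Oc4cc(OC)c(OC)c(OC)c4Oc4cc(OC)c(Oc5cc(OC)c(OC)c(OC)c5Oc5cc(OC)c(OC)c(OC)c5)c(OC)c4)c(OC)c3)c2)c(OC)c1 | intermediate
24 | formate ester of phenol 25 (formed in the flask, not isolated) | COc1cc(OC)c(Oc2cc(OC)c(OC=O)c(Oc3cc(OC)c(OC)c(OC)c3Oc3cc(OC)c(Oc4cc(OC)c(OC)c(OC)c4Oc4cc(OC)c(Oc5cc(OC)c(OC)c(OC)c5Oc5cc(OC)c(OC)c(OC)c5)c(OC)c4)c(OC)c3)c2)c(OC)c1 | intermediate
25 | permethylated octamer phenol, free hydroxyl on C4 of ring B, twenty methoxy groups | COc1cc(OC)c(Oc2cc(OC)c(O)c(Oc3cc(OC)c(OC)c(OC)c3Oc3cc(OC)c(Oc4cc(OC)c(OC)c(OC)c4Oc4cc(OC)c(Oc5cc(OC)c(OC)c(OC)c5Oc5cc(OC)c(OC)c(OC)c5)c(OC)c4)c(OC)c3)c2)c(OC)c1 | intermediate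
26 | CNP0175816.0, octameric polyhydroxylated phenyl ether with twenty-one hydroxyls | Oc1cc(O)c(Oc2cc(O)c(O)c(Oc3cc(O)c(O)c(O)c3Oc3cc(O)c(Oc4cc(O)c(O)c(O)c4Oc4cc(O)c(Oc5cc(O)c(O)c(O)c5Oc5cc(O)c(O)c(O)c5)c(O)c4)c(O)c3)c2)c(O)c1 | target

Total step count: 13. Longest linear sequence: 13 steps (from 1 and 2 to 26).

Steps most likely to fail

Step 11. The first phenoxide may attack a fluorine beside the formyl group instead of the para one, the hexamer may add twice, or methoxide may exchange an aryloxy group already installed. The fallback fixes the para C–O bond by a route that cannot give the ortho isomer and then runs the remaining substitutions as separate, monitored operations. It sets out from 20, which would be coupled with purchased 1-bromo-3,5-difluorobenzene (CuI, picolinic acid, K3PO4, DMSO, 100 °C) to give 1-(3,5-difluorophenoxy)-2,4,6-trimethoxybenzene F1. Deprotonation of F1 between the two fluorines (LiN(i-Pr)2, THF, −78 °C) and a DMF quench should give 21 as an isolated, purified compound, at which point the fallback is back on the route. From there 21 would be treated with 18 and K2CO3 to give isolated 22, and 22 with NaOMe to give 23.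

Step 3 (and its repeat, step 7). Insertion of copper into the C–Br bond between two methoxy groups may be too slow, so that the bromide is reduced or the electron-rich phenol is oxidised. The fallback replaces the copper coupling by an uncatalysed SNAr on the corresponding aryl fluoride. It sets out from 6, which would be protected as 2-(4-bromo-3,5-dimethoxyphenyl)-1,3-dioxolane F2 (ethylene glycol, TsOH, toluene, reflux). Bromine–lithium exchange and fluorination (n-BuLi, THF, −78 °C; then N-fluorobenzenesulfonimide) should give 2-(4-fluoro-3,5-dimethoxyphenyl)-1,3-dioxolane F3, and aqueous HCl in THF should release 4-fluoro-3,5-dimethoxybenzaldehyde F4. Phenol 5 would then displace the fluoride of F4 (K2CO3, DMSO, 120 °C), activated by the para-formyl group, and the fallback returns at 7. For step 7 the same F4 would be used with 12 and return at 13.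

Step 13. Demethylation may stop short of all twenty ethers, boron may stay bound to the vicinal triols, and the free polyphenol may oxidise during isolation. The fallback captures the crude product as a stable derivative that can be purified on silica and then releases it under non-oxidising conditions. It sets out from 25: after BBr3 and the aqueous quench, the crude material would be acetylated (Ac2O, pyridine, rt) to the henicosaacetate of the target F5. Chromatography of F5 removes partly methylated material, which can be resubmitted. Acid-catalysed methanolysis of F5 (HCl in degassed MeOH, rt) should then return to the route at 26.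

Further compounds
F1 | step 11 | 1-(3,5-difluorophenoxy)-2,4,6-trimethoxybenzene | COc1cc(OC)c(Oc2cc(F)cc(F)c2)c(OC)c1
F2 | step 3 | 2-(4-bromo-3,5-dimethoxyphenyl)-1,3-dioxolane | COc1cc(C2OCCO2)cc(OC)c1Br
F3 | step 3 | 2-(4-fluoro-3,5-dimethoxyphenyl)-1,3-dioxolane | COc1cc(C2OCCO2)cc(OC)c1F
F4 | step 3 | 4-fluoro-3,5-dimethoxybenzaldehyde | COc1cc(C=O)cc(OC)c1F
F5 | step 13 | henicosaacetate of the target octamer | CC(=O)Oc1cc(OC(C)=O)c(Oc2cc(OC(C)=O)c(OC(C)=O)c(Oc3cc(OC(C)=O)c(OC(C)=O)c(OC(C)=O)c3Oc3cc(OC(C)=O)c(Oc4cc(OC(C)=O)c(OC(C)=O)c(OC(C)=O)c4Oc4cc(OC(C)=O)c(Oc5cc(OC(C)=O)c(OC(C)=O)c(OC(C)=O)c5Oc5cc(OC(C)=O)c(OC(C)=O)c(OC(C)=O)c5)c(OC(C)=O)c4)c(OC(C)=O)c3)c2)c(OC(C)=O)c1
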